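The data stem from a simulated flask from invented constants, and the scatter is random.

Whatever else J does on the way, in the reactions considered each J that ends as E or X has passed through G, and G has two exits: G → X by itself, and G + L → E, whose rate follows dissolved L. The ratio of E made to X made therefore contains one concentration, dissolved L. While L stays steady, the exits behave as two parallel drains with fixed time constants, the second being pseudo-first-order.

all flasks: Z 0.014 mM (held)
- elm: J 1.2 × 10⁻⁴ M; Q 1 mM; run made earlier
- maple: J 1.6 × 10⁻⁴ M; Q 1 mM; run made earlier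
- larch: J 2.0 × 10⁻⁴ M; Q 1.9 mM; run made earlier
- south: J 2.0 × 10⁻⁴ M; Q 1.00 mM; time 2.0 min
- east: J 1.2 × 10⁻⁴ M; Q 4.00 mM; time 8.0 min

1. the flask that ends with the higher share of E in all that became E or X, or "neither" when 2 percentage points or less lies between them (south / east / neither)
2. share of E in all that became E or X, south
3. share of E in all that became E or X, east

| run | time / s | E / % | X / % |
|---|---|---|---|
| elm | 10.0 | 0 | 0 |
| elm | 12.0 | 0.2 | 0.2 |
| elm | 25.0 | 0.2 | 0 |
| elm | 40.0 | 0.4 | 1.7 |
| elm | 80.0 | 4.3 | 8.8 |
| maple | 15.0 | 0.6 | 0.7 |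
| maple | 30.0 | 0.7 | 0.2 |
| maple | 50.0 | 1.1 | 3.4 |
| maple | 60.0 | 2.1 | 4.0 |
| maple | 80.0 | 4.4 | 8.3 |
| larch | 10.0 | 0 | 0 |
| larch | 20.0 | 0 | 0.2 |
| larch | 40.0 | 0.6 | 2.6 |
| larch | 60.0 | 1.9 | 4.3 |
| larch | 80.0 | 3.6 | 8.4 |

(scatter of a reading: 0.5 percentage points)

The early rows say little: elm at 12.0 s shows E at 0.2% beside a scatter of 0.5 percentage points. The last rows carry the weight, and E over E plus X reads 32.8% in elm, 34.6% in maple and 30.0% in larch, so these runs are read as one value despite their different J and Q. Larch at 60.0 s reads 30.6%, which shows no drift towards its last row. Pooled, the last rows give 32.5% for the exit share, the part of all that left G which left as E.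

South and east hold Z at the same 0.014 mM, and neither J nor Q stands on the reacting side of either exit among the reactions considered, so this reckoning, which takes dissolved L as equal in the two flasks, puts both at 32.5%, with 2 points as the margin, and gives neither. The weak point is east, whose 4.00 mM of Q lies beyond larch's 1.9 mM.

The forecast gives 33% for south, 34% for east and neither, holding that “dissolved L must reach its plateau early”.

The flasks give 33.2% in south and 33.3% in east, and the answer to which ends higher is neither.

    J + L → Q + D (k = 1600 M⁻¹ s⁻¹)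
    D + L → Q + G (k = 361 M⁻¹ s⁻¹)
    G → X (k = 0.0289 s⁻¹)
    G + L → Q + E (k = 1030 M⁻¹ s⁻¹)
    Z ⇌ L, rate k5*(csat - [L]) (kL = 27.7 s⁻¹)

In south at 2.00 min, dissolved L stands at 1.40 × 10⁻⁵ M, so G + L → E drains G with a rate constant of 0.0144 s⁻¹, half of the 0.0289 s⁻¹ of G → X. East at 8.00 min holds L at 1.40 × 10⁻⁵ M. The neighbouring flask, south with J at 1.2 × 10⁻⁴ M, holds L at 1.40 × 10⁻⁵ M and X at 16.1%, so the exit share of 32.5% reckons its E at 7.75%. That flask holds E at 8.03%, a share of 33.2%.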